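**Retrosynthetic overview**
1. The target is reached from the spiro enone of ring A (C1-methyl, C1=C2, C3=O) by α′-bromination at C4, 1,2-reduction at C3 and one inversion at C3; both stereocentres are relayed from the spiro carbon C6 by substrate control.
2. The spiro enone comes from a spiro vinylogous ester (C1=O, C3–O-isobutyl) by methyl addition and Stork–Danheiser transposition.
3. The spiro vinylogous ester comes from a catalytic asymmetric Diels–Alder reaction of an exocyclic enone with 2-bromo-3-methylbuta-1,3-diene, which forms C7–C8 and C6–C11 at once. Enabling feature: ring B is a cyclohexene (C9=C10 flanked by C8H2 and C11H2) whose two remaining atoms are C7H2 and the spiro carbon C6, and C6 is bonded to ring-A carbon C1, which can be a carbonyl, so that C6=C7 becomes an electron-poor exocyclic alkene.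
4. Ring order: ring A is bought (dimedone); ring B is closed in the key step; the diene is made from 3-methylbuta-1,2-diene.

Key step: step 5

Remark on numbering: all spiro compounds are named with the route numbering ring A = C1–C5, spiro carbon = C6, ring B = C7H2–C8H2–C9(CH3)=C10(Br)–C11H2; CIP descriptors change along the route without any change in spatial arrangement.
Remark on the chemistry (assumption): the chiral acid of step 5 is a confined imidodiphosphorimidate (IDPi) Brønsted acid built from two 3,3′-diaryl-BINOL units with two N–SO2CF3 groups; which antipode gives the required spiro configuration cannot be predicted from the structure, and is found by trial.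

**Step 1**
Reactants: 1 dimedone (5,5-dimethylcyclohexane-1,3-dione)
Product: 2 5,5-dimethyl-3-(2-methylpropoxy)cyclohex-2-en-1-one
Conditions: TsOH·H2O (cat.), toluene, reflux, Dean–Stark trap
Reagents that add atoms: 2-methylpropan-1-ol, CC(C)CO
Why: Acid-catalysed enol etherification of the symmetrical 1,3-diketone with azeotropic removal of water can give only this vinylogous ester, and no stereocentre is formed.

**Step 2**
Reactants: 2 5,5-dimethyl-3-(2-methylpropoxy)cyclohex-2-en-1-one
Product: 3 6-[(dimethylamino)methyl]-5,5-dimethyl-3-(2-methylpropoxy)cyclohex-2-en-1-one (racemic)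
Conditions: LiN(iPr)2, THF, −78 °C; then Me2N=CH2+ I−, −78 °C → rt
Reagents that add atoms: dimethylmethyleneammonium iodide, C=[N+](C)C.[I-]
Why: Kinetic deprotonation of a vinylogous ester occurs at the α′ CH2 between C=O and CMe2, and the enolate is aminomethylated by the iminium salt (Mannich reaction); the new stereocentre is racemic and is erased in step 3.

**Step 3**
Reactants: 3 6-[(dimethylamino)methyl]-5,5-dimethyl-3-(2-methylpropoxy)cyclohex-2-en-1-one
Product: 5 5,5-dimethyl-6-methylidene-3-(2-methylpropoxy)cyclohex-2-en-1-one, via trimethylammonium iodide 4 (not isolated)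
Conditions: MeI, Et2O, rt; then aq NaHCO3, CH2Cl2, rt
Reagents that add atoms: none
Why: N-Quaternisation followed by base-induced β-elimination of trimethylamine (Hofmann-type, E1cB) should unveil the exocyclic enone, which cannot isomerise into the ring because C5 is quaternary; no stereocentre remains.

**Step 4**
Reactants: 6 3-methylbuta-1,2-diene
Product: 8 2-bromo-3-methylbuta-1,3-diene, via allylic dibromide 7 (not isolated)
Conditions: Br2, CH2Cl2, −78 °C; then DBU, 0 °C → rt; distillation
Reagents that add atoms: bromine, BrBr
Why: Electrophilic bromination of the allene at its central carbon gives the tertiary allylic dibromide, and E2 dehydrobromination (methyl hydrogen and tertiary bromide) should leave the 2-bromodiene; no stereocentre is involved.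

**Step 5**
Reactants: 5 5,5-dimethyl-6-methylidene-3-(2-methylpropoxy)cyclohex-2-en-1-one; 8 2-bromo-3-methylbuta-1,3-diene
Product: 9 (6R)-10-bromo-5,5,9-trimethyl-3-(2-methylpropoxy)spiro[5.5]undeca-2,9-dien-1-one
Conditions: 8 (3 equiv), IDPi Brønsted acid (3 mol%, antipode chosen for the 6R adduct), 4 Å MS, CH2Cl2, −40 °C
Reagents that add atoms: none
Why: The confined chiral acid hydrogen-bonds to or protonates the C1 carbonyl of 5 and lowers the LUMO of the exocyclic enone, and the diene adds in a concerted but strongly asynchronous [4+2] cycloaddition in which the bond to the unhindered exocyclic CH2 (C7) runs ahead of the bond to the fully substituted C6. The closest known reaction type is the acid-catalysed enantioselective spirocyclising Diels–Alder reaction of α-methylene cycloalkanones with 2,3-disubstituted butadienes. Ring B, a six-membered carbocycle, is closed by the intermolecular [4+2] cycloaddition itself, suprafacially on both components. The only new stereocentre, the quaternary spiro carbon C6, is set by the catalyst, whose chiral anion pocket shields one enantiotopic face of the planar, achiral enone; the diene has no terminal substituents, so no endo/exo question arises. The step needs regioselectivity (C7 to the diene terminus next to C–CH3, C6 to the terminus next to C–Br), which the polarisation of both partners should secure: C7 carries the largest LUMO coefficient, and the terminus next to the methyl-bearing carbon is the more nucleophilic because the developing allyl cation is then tertiary with bromine on its nodal central carbon. It also needs site selectivity for C6=C7 over C2=C3, which follows from C2=C3 being the electron-rich enol-ether double bond of the vinylogous ester.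

**Step 6**
Reactants: 9 (6R)-10-bromo-5,5,9-trimethyl-3-(2-methylpropoxy)spiro[5.5]undeca-2,9-dien-1-one
Product: 11 (6R)-10-bromo-1,5,5,9-tetramethylspiro[5.5]undeca-1,9-dien-3-one, via tertiary carbinol 10 (not isolated)
Conditions: MeLi, CeCl3, THF, −78 → 0 °C; then 1 M HCl, THF, rt
Reagents that add atoms: methyllithium, [Li]C
Why: 1,2-Addition of the weakly basic organocerium reagent to the hindered C1 carbonyl, then acid hydrolysis of the enol ether and loss of water (Stork–Danheiser transposition), should give the transposed enone; the carbinol centre of 10 is inconsequential, the spiro centre is untouched and the vinyl bromide is inert at low temperature.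

**Step 7**
Reactants: 11 (6R)-10-bromo-1,5,5,9-tetramethylspiro[5.5]undeca-1,9-dien-3-one
Product: 13 (4S,6S)-4,10-dibromo-1,5,5,9-tetramethylspiro[5.5]undeca-1,9-dien-3-one, via silyl dienol ether 12 (not isolated)
Conditions: LiN(iPr)2, Me3SiCl, THF, −78 °C; then NBS, −78 → 0 °C
Reagents that add atoms: N-bromosuccinimide, O=C1CCC(=O)N1Br
Why: Kinetic α′-deprotonation at C4 and electrophilic bromination of the silyl dienol ether should occur from the face opposite the pseudoaxial C7 methylene on C6, placing bromine equatorial and syn to C11 (substrate control by the spiro centre); this is also expected to be the thermodynamically preferred epimer.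

**Step 8**
Reactants: 13 (4S,6S)-4,10-dibromo-1,5,5,9-tetramethylspiro[5.5]undeca-1,9-dien-3-one
Product: 14 (3R,4S,6S)-4,10-dibromo-1,5,5,9-tetramethylspiro[5.5]undeca-1,9-dien-3-ol
Conditions: iBu2AlH, CH2Cl2, −78 °C; aq Rochelle salt work-up
Reagents that add atoms: none
Why: Diastereoselective 1,2-hydride reduction: the bulky hydride should attack the conformationally locked bromoenone from the face opposite the axial C5 methyl group, giving the pseudoaxial alcohol cis to the equatorial bromide, without reducing either C–Br bond at this temperature.

**Step 9**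
Reactants: 14 (3R,4S,6S)-4,10-dibromo-1,5,5,9-tetramethylspiro[5.5]undeca-1,9-dien-3-ol
Product: 15 (3S,4S,6S)-4,10-dibromo-1,5,5,9-tetramethylspiro[5.5]undeca-1,9-dien-3-yl 4-nitrobenzoate
Conditions: 4-O2NC6H4CO2H, PPh3, DIAD, toluene, 0 °C → rt
Reagents that add atoms: 4-nitrobenzoic acid, O=C(O)c1ccc(cc1)[N+](=O)[O-]
Why: Mitsunobu reaction: the oxyphosphonium of the axial allylic alcohol should be displaced by the carboxylate with SN2 inversion from the open equatorial direction, which sets the C3 configuration of the target, trans to bromine.

**Step 10**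
Reactants: 15 (3S,4S,6S)-4,10-dibromo-1,5,5,9-tetramethylspiro[5.5]undeca-1,9-dien-3-yl 4-nitrobenzoate
Product: 16 (3S,4S,6S)-4,10-dibromo-1,5,5,9-tetramethylspiro[5.5]undeca-1,9-dien-3-ol (target)
Conditions: K2CO3 (0.2 equiv), MeOH, 0 °C
Reagents that add atoms: none
Why: Mild transesterification of the activated aryl ester should free the alcohol without touching a stereocentre; the diequatorial trans-bromohydrin cannot readily reach the anti-periplanar geometry needed for epoxide closure under these cold, brief conditions.

**Compound list**
1 | dimedone (5,5-dimethylcyclohexane-1,3-dione) | O=C1CC(=O)CC(C)(C)C1 | starting material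
2 | 5,5-dimethyl-3-(2-methylpropoxy)cyclohex-2-en-1-one | CC(C)COC1=CC(=O)CC(C)(C)C1 | intermediate
3 | 6-[(dimethylamino)methyl]-5,5-dimethyl-3-(2-methylpropoxy)cyclohex-2-en-1-one (racemic) | CN(C)CC1C(=O)C=C(OCC(C)C)CC1(C)C | intermediate
4 | [6,6-dimethyl-4-(2-methylpropoxy)-2-oxocyclohex-3-en-1-yl]-N,N,N-trimethylmethanaminium iodide (racemic, not isolated) | C[N+](C)(C)CC1C(=O)C=C(OCC(C)C)CC1(C)C.[I-] | intermediate
5 | 5,5-dimethyl-6-methylidene-3-(2-methylpropoxy)cyclohex-2-en-1-one | C=C1C(=O)C=C(OCC(C)C)CC1(C)C | intermediate
6 | 3-methylbuta-1,2-diene | CC(C)=C=C | starting material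
7 | 2,3-dibromo-3-methylbut-1-ene (not isolated) | C=C(Br)C(C)(C)Br | intermediate
8 | 2-bromo-3-methylbuta-1,3-diene | C=C(C)C(Br)=C | intermediate
9 | (6R)-10-bromo-5,5,9-trimethyl-3-(2-methylpropoxy)spiro[5.5]undeca-2,9-dien-1-one | O=C1C=C(OCC(C)C)CC(C)(C)[C@]12CCC(C)=C(Br)C2 | intermediate
10 | (6R)-10-bromo-1,5,5,9-tetramethyl-3-(2-methylpropoxy)spiro[5.5]undeca-2,9-dien-1-ol (C1 epimers, not isolated) | CC1(O)C=C(OCC(C)C)CC(C)(C)[C@]12CCC(C)=C(Br)C2 | intermediate
11 | (6R)-10-bromo-1,5,5,9-tetramethylspiro[5.5]undeca-1,9-dien-3-one | CC1=CC(=O)CC(C)(C)[C@]12CCC(C)=C(Br)C2 | intermediate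
12 | (6S)-10-bromo-1,5,5,9-tetramethyl-3-(trimethylsilyloxy)spiro[5.5]undeca-1,3,9-triene (not isolated) | CC1=CC(O[Si](C)(C)C)=CC(C)(C)[C@]12CCC(C)=C(Br)C2 | intermediate
13 | (4S,6S)-4,10-dibromo-1,5,5,9-tetramethylspiro[5.5]undeca-1,9-dien-3-one | CC1=CC(=O)[C@@H](Br)C(C)(C)[C@]12CCC(C)=C(Br)C2 | intermediate
14 | (3R,4S,6S)-4,10-dibromo-1,5,5,9-tetramethylspiro[5.5]undeca-1,9-dien-3-ol (OH cis to the C4 bromine) | CC1=C[C@@H](O)[C@@H](Br)C(C)(C)[C@]12CCC(C)=C(Br)C2 | intermediate
15 | (3S,4S,6S)-4,10-dibromo-1,5,5,9-tetramethylspiro[5.5]undeca-1,9-dien-3-yl 4-nitrobenzoate | CC1=C[C@H](OC(=O)c3ccc(cc3)[N+](=O)[O-])[C@@H](Br)C(C)(C)[C@]12CCC(C)=C(Br)C2 | intermediate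
16 | (3S,4S,6S)-4,10-dibromo-1,5,5,9-tetramethylspiro[5.5]undeca-1,9-dien-3-ol | CC1=C[C@H](O)[C@@H](Br)C(C)(C)[C@]12CCC(C)=C(Br)C2 | target

**Step count and risks**
Total step count: 10. Longest linear sequence: 9 (steps 1, 2, 3, 5, 6, 7, 8, 9, 10; step 4 is the side branch).

Steps most likely to fail:

1. Step 5. The diene may add in the reversed orientation (the bromine-bearing end forming the first bond), the catalyst may fail to activate or to discriminate the faces of the very hindered exocyclic alkene, or the enone may oligomerise faster than it cycloadds. The fallback sets out from 5 and 8 and returns at 11; it replaces bromine by a silicon placeholder that cannot stabilise charge on its own carbon, so that methyl alone directs. Compound 8 is converted with Mg in THF into (3-methylbuta-1,3-dien-2-yl)magnesium bromide F1, which is silylated with Me3SiCl to 2-methyl-3-(trimethylsilyl)buta-1,3-diene F2. Acid-catalysed Diels–Alder reaction of 5 with F2 under the step 5 conditions should give the spiro vinylsilane F3. Methylcerium addition gives the tertiary carbinol F4 (not isolated), and hydrolysis with aqueous oxalic acid gives the silyl enone F5. Ipso-bromodesilylation of F5 with NBS in MeCN at 0 °C (attack at the silicon-bearing C10, tertiary β-silyl cation at C9, loss of the silyl group) returns 11.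

2. Step 9. The activated axial oxygen may be lost by E2 elimination with the anti-periplanar C4 hydrogen, or the allylic oxyphosphonium may ionise and give retention or allylic transposition. The fallback sets out from 14 and returns at 16 and makes no new compound (F0); it uses thermodynamic control instead of SN2 inversion. Meerwein–Ponndorf–Verley/Oppenauer equilibration of 14 with Al(OiPr)3 in iPrOH containing a little acetone shuttles the alcohol through ketone 13 and should accumulate the equatorial alcohol 16, because only in 14 is the hydroxyl syn-axial to the axial C5 methyl group.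

3. Step 7. Facial selectivity of bromine delivery to the dienol ether may be poor (each face carries a C5 methyl), and γ-deprotonation or double bromination may compete. The fallback sets out from 11 and returns at 16; it introduces C4–Br and C3–OH together by anti addition. Luche reduction (NaBH4, CeCl3, MeOH) of 11 gives the allylic alcohol F6 as an inconsequential C3 epimer mixture. Dehydration with the Burgess reagent (only C4 carries β-hydrogens) gives the ring-A diene F7. NBS in aqueous acetone should then form the bromonium ion at the C4 terminus on the face opposite the pseudoaxial C7 methylene, and anti opening by water at allylic C3 gives 16 with the trans relationship fixed by the mechanism.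

**Further compounds**
F1 | step 5 | (3-methylbuta-1,3-dien-2-yl)magnesium bromide (not isolated) | C=C(C)C(=C)[Mg]Br
F2 | step 5 | 2-methyl-3-(trimethylsilyl)buta-1,3-diene | C=C(C)C(=C)[Si](C)(C)C
F3 | step 5 | (6R)-5,5,9-trimethyl-3-(2-methylpropoxy)-10-(trimethylsilyl)spiro[5.5]undeca-2,9-dien-1-one | O=C1C=C(OCC(C)C)CC(C)(C)[C@]12CCC(C)=C([Si](C)(C)C)C2
F4 | step 5 | (6R)-1,5,5,9-tetramethyl-3-(2-methylpropoxy)-10-(trimethylsilyl)spiro[5.5]undeca-2,9-dien-1-ol (C1 epimers, not isolated) | CC1(O)C=C(OCC(C)C)CC(C)(C)[C@]12CCC(C)=C([Si](C)(C)C)C2
F5 | step 5 | (6R)-1,5,5,9-tetramethyl-10-(trimethylsilyl)spiro[5.5]undeca-1,9-dien-3-one | CC1=CC(=O)CC(C)(C)[C@]12CCC(C)=C([Si](C)(C)C)C2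
F0 | step 9 | none | none
F6 | step 7 | (6R)-10-bromo-1,5,5,9-tetramethylspiro[5.5]undeca-1,9-dien-3-ol (C3 epimers) | CC1=CC(O)CC(C)(C)[C@]12CCC(C)=C(Br)C2
F7 | step 7 | (6S)-10-bromo-1,5,5,9-tetramethylspiro[5.5]undeca-1,3,9-triene | CC1=CC=CC(C)(C)[C@]12CCC(C)=C(Br)C2
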